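The trap in these readings was to lay the two percent columns side by side and see a ceiling that falls with heat, but the columns stand on different charges and different clocks.

| flask | solid substrate | temperature | remark | time |
|---|---|---|---|---|
| cedar | 28 mM | 55 °C | run made earlier |  |
| oak | 44 mM | 88 °C | run made earlier |  |
| beta | 20 mM | 70 °C |  | 4.0 h |
| zeta | 20 mM |  | at 40 °C until 50 min, from then on at 100 °C | 4.0 h |
| gamma | 20 mM | 100 °C |  | 4.0 h |
| delta | 20 mM | 40 °C |  | 4.0 h |

- cedar (time / h: target / %): 2.00: 6; 4.00: 13; 6.00: 14; 8.00: 21; 10.0: 22
- oak (time / min: target / %): 10.0: 0; 30.0: 0; 50.0: 1; 80.0: 4; 120: 2

(readings scatter by 1.5 percentage points)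

- as a solid, counted per litre of solution: solid substrate
- the analysis behind the earlier runs scatters by 1.5 percentage points, standard deviation
- at the start none of the solid substrate is in solution
- what has only dissolved of solid substrate counts as not reacted

* the flask that comes out highest in amount of target, in percent of the solid substrate charged, or "all alike" when all lie within 1.5 percentage points (beta / zeta / gamma / delta / all alike)
* target at the end, in percent of the solid substrate charged, beta
* target at the end, in percent of the solid substrate charged, zeta
* target at the end, in percent of the solid substrate charged, gamma
* target at the end, in percent of the solid substrate charged, delta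

So I read both tables again as c(target) in mM against hours. In the oak table the fall from 4 % to 2 % is 2 percentage points against a scatter of 1.5 points per reading, so I could not read a plateau from those rows. A straight line through the origin gave 0.682 mM/h for the cedar run and 0.663 mM/h for the oak run, nearly equal despite different temperatures and charges.

I supposed that what dissolves passes on to target quickly, which would make dissolving the rate-limiting step, and the two nearly equal slopes fitted that supposition. I called the slope the supply rate: the mM of target formed per hour while solid remains. While solid remains, the percentage of target is then supply rate times time, divided by the charge. Beta, zeta, gamma and delta share their charge and time, so the reckoning gave each 13.6 %. That uses 2.73 mM of the 20 mM charged. Delta, gamma and zeta stand at temperatures outside those of the runs, so this was an extrapolation, but I committed to "all alike".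

The forecast differed from my reckoning: it named delta highest, with beta 8 %, zeta 2.5 %, gamma 1.5 % and delta 10 %, holding that “heat speeds the approach but lowers the ceiling”.

The flasks gave beta 14.0 %, zeta 14.0 %, gamma 14.0 % and delta 14.0 %, so the outcome was all alike, against my 13.6 %.

    starting material → target, rate k1*[starting material]/(1 + ([starting material]/sat1)) (0.310 mM, k = 0.0780 /s, Ea = 82.0 kJ/mol)
    solid substrate ⇌ starting material, rate k2*(cs2 - [starting material]) while solid is left; crystals form when [starting material] > cs2 (solubility = 1.30 mM, k = 1.50 × 10⁻⁴ /s)
    starting material + target → side product (k = 0.00180 /M/s, Ea = 66.0 kJ/mol)
    (constants at 40 °C)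

The neighbour of gamma held the same temperature and time but had 80 mM of solid substrate. The supply rate of 0.682 mM/h gave 2.73 mM of target in that flask, which is 3.41 % of its charge. The neighbour gave 3.51 %, or 2.81 mM, while gamma itself gave 2.80 mM. At the end of the neighbour flask, 96 % of the charged solid substrate was still there, solid or dissolved.

The runs were computed for substances that don't exist, noise included.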